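**Plan**

- Target: fisetinidol-(4α→8)-[fisetinidol-(4β→6)]-catechin. Retrosynthetic cuts: the twelve O-benzyl bonds; in the unit on C8, C3–O/C4–H (hydroboration) and then C4–C8 (palladium carbene coupling of a flavanone hydrazone with a C8 bromide); in the unit on C6, O1–C2 (Mitsunobu) and C2–aryl (Grignard), then C3–C4 together with the acyl O1–C2 bond (key step); finally the benzylic C–C6 bond.
- Enabling feature: in the fisetinidol unit on catechin C6 the oxygen at C3 and the aryl group at C4 are cis on ring C, the atoms O1–C2–C3 are a benzyloxyacetyl unit esterified to the ring A phenol, and C4 is the benzylic carbon ortho to that phenol. Ring A can therefore act as an o-quinone methide and C2–C3 as an azolium enolate.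
- Forward order: catechin is perbenzylated, brominated at C8 and iodinated at C6; the C6 Grignard reagent adds to a ring A aldehyde; the carbinol becomes the sulfone; the annulation closes ring C of the first unit as a lactone. This ring is opened at the lactol stage to take up ring B and is closed again by etherification. The second unit arrives as a preformed chromanone at C8–Br and is finished by hydroboration and hydrogenolysis.
- Stereochemistry: catechin C2/C3 from the chiral pool; C3/C4 of the unit on C6 from the triazolium catalyst (cis); its C2 from a chelation-controlled aryl addition followed by inversion; C2 of the unit on C8 from a ligand-controlled conjugate addition, its C3/C4 from syn hydroboration anti to the C2 aryl group.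

Key step: step 9

Assumption: the absolute sense of induction of the triazolium salt (step 9) and of the pyridine-oxazoline ligand (step 14) is assigned by analogy with simpler substrates; both are available as either antipode, so a reversed sense is corrected by exchanging the antipode and nothing else changes.

In the names below, "catechin-6-yl residue" means (2R,3S)-3,5,7-tris(benzyloxy)-2-[3,4-bis(benzyloxy)phenyl]-8-bromochroman-6-yl.

**Route**

Step 1
Reactants: 1 (+)-catechin
Product: 2 (2R,3S)-5,7-bis(benzyloxy)-2-[3,4-bis(benzyloxy)phenyl]chroman-3-ol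
Conditions: BnBr (4.4 equiv), K2CO3, DMF, 0 °C → rt
Reagents that add atoms: benzyl bromide BrCc1ccccc1
Why: Williamson etherification in which carbonate ionises only the four phenols, so the secondary 3-OH should stay free and C2/C3 are not touched.

Step 2
Reactants: 2 tetra-O-benzylcatechin
Product: 3 (2R,3S)-3,5,7-tris(benzyloxy)-2-[3,4-bis(benzyloxy)phenyl]chromane
Conditions: NaH, BnBr, DMF, 0 °C → rt
Reagents that add atoms: benzyl bromide BrCc1ccccc1
Why: Williamson etherification of the sodium alkoxide, which removes the last acidic proton before the organometallic steps.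

Step 3
Reactants: 3 penta-O-benzylcatechin
Product: 4 8-bromo-penta-O-benzylcatechin
Conditions: NBS (1.0 equiv), CH2Cl2, −78 °C → rt
Reagents that add atoms: N-bromosuccinimide O=C1CCC(=O)N1Br
Why: electrophilic aromatic bromination, in which C8 of the phloroglucinol-type ring A is the more accessible and more nucleophilic position, so one equivalent should stop at the 8-bromide.

Step 4
Reactants: 4 8-bromo-penta-O-benzylcatechin
Product: 5 8-bromo-6-iodo-penta-O-benzylcatechin
Conditions: NIS (1.1 equiv), CF3CO2H (10 mol%), MeCN/CH2Cl2, 0 °C → rt, dark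
Reagents that add atoms: N-iodosuccinimide O=C1CCC(=O)N1I
Why: electrophilic aromatic iodination at C6, the only open ring A position, which is still activated by two ortho oxygens and one para oxygen.

Step 5
Reactants: 6 4-(benzyloxy)-2-hydroxybenzaldehyde
Product: 7 4-(benzyloxy)-2-(tert-butyldimethylsilyloxy)benzaldehyde
Conditions: TBSCl, imidazole, CH2Cl2, rt
Reagents that add atoms: tert-butyldimethylsilyl chloride CC(C)(C)[Si](C)(C)Cl
Why: imidazole-promoted silylation of the phenol, so that the aldehyde consumes only one equivalent of the valuable Grignard reagent in step 6.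

Step 6
Reactants: 5 8-bromo-6-iodo-penta-O-benzylcatechin; 7 silylated ring A aldehyde
Product: 10 (4-benzyloxy-2-hydroxyphenyl)(catechin-6-yl residue)methanol as both carbinol epimers, via C6 arylmagnesium chloride 8 (not isolated), via silyl ether carbinol 9 (not isolated)
Conditions: i-PrMgCl·LiCl (1.1 equiv), THF, −40 °C; 7, −40 → 0 °C; aq. NH4Cl, crude 9 in THF, Bu4NF, 0 °C
Reagents that add atoms: none
Why: iodine–magnesium exchange is far faster at C–I than at C–Br, the arylmagnesium undergoes Grignard addition to the aldehyde and fluoride removes the silyl group; the new carbinol centre is formed without control, which is harmless because it becomes trigonal in step 9.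

Step 7
Reactants: 10 o-hydroxybenzhydrol
Product: 11 5-benzyloxy-2-[(catechin-6-yl residue)(p-tolylsulfonyl)methyl]phenol as both epimers at the sulfonyl carbon
Conditions: p-TolSO2H (2 equiv), MgSO4, CH2Cl2, rt
Reagents that add atoms: p-toluenesulfinic acid Cc1ccc(cc1)S(=O)O
Why: SN1-type substitution in which the weakly acidic sulfinic acid ionises the doubly donor-stabilised benzhydrol (benzhydryl cation/o-quinone methide) and the sulfinate captures it at sulfur to give a storable sulfone.

Step 8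
Reactants: 12 benzyloxyacetyl chloride
Product: 13 4-nitrophenyl benzyloxyacetate
Conditions: 4-nitrophenol, Et3N, CH2Cl2, 0 °C → rt
Reagents that add atoms: 4-nitrophenol Oc1ccc(cc1)[N+](=O)[O-]
Why: O-acylation of a phenol by an acid chloride, giving the activated ester that a carbene can turn over.

Step 9
Reactants: 11 ring A sulfone; 13 4-nitrophenyl benzyloxyacetate
Product: 16 (3S,4R)-3,7-bis(benzyloxy)-4-(catechin-6-yl residue)chroman-2-one (3,4-cis), via ring A o-quinone methide 14 (not isolated), via azolium enolate 15 (not isolated)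
Conditions: 13 (2 equiv), (5aR,10bS)-2-mesityl-5a,10b-dihydro-4H,6H-indeno[2,1-b][1,2,4]triazolo[4,3-d][1,4]oxazin-2-ium tetrafluoroborate (15 mol%), Cs2CO3 (2.5 equiv), 4 Å molecular sieves, THF, 0 °C, pH 7 buffer quench at full conversion of 11
Reagents that add atoms: none
Why: Cs2CO3 deprotonates the phenol of 11 and expels p-toluenesulfinate (E1cB) to give the ring A o-quinone methide 14, while the carbene freed from the triazolium salt is acylated by ester 13 and the acyl azolium loses its acidic α-proton to give the (Z)-azolium enolate 15; the enolate carbon adds to the methide carbon (C3–C4, ring A rearomatises) and the phenoxide then attacks the acyl azolium (O1–C2) and releases the carbene. The closest known reaction type is the N-heterocyclic carbene catalysed formal (4+2) annulation of azolium enolates with o-quinone methides generated in situ from 2-(sulfonylalkyl)phenols, which gives cis-3,4-dihydrocoumarins. Ring C closes as the δ-lactone by 6-exo-trig acyl substitution after the intermolecular Michael-type C–C bond formation, the two events together amounting to an oxa-Diels–Alder-like closure. C3 is set by the catalyst, whose aminoindane wall leaves one face of the enolate open, and C4 follows from the compact endo-type stacking of the (E)-quinone methide on that face, which places H3 and H4 syn and gives the cis lactone independently of the remote catechin centres. The step needs kinetic cis diastereoselection, catalyst-set absolute configuration and attack at the exocyclic methide carbon only, and these are secured by the enforced Z geometry of the α-benzyloxy enolate, the fixed s-cis oxadiene of the quinone methide and the single free phenol next to the sulfonyl-bearing carbon. Because the 7-benzyloxy group and the twisted, di-ortho-substituted catechin ring make 14 a weak electrophile and C3–H of 16 is epimerisable, excess ester, 0 °C and a prompt quench are prescribed.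

Step 10
Reactants: 16 cis lactone
Product: 17 (3S,4R)-3,7-bis(benzyloxy)-4-(catechin-6-yl residue)chroman-2-ol as an anomeric mixture
Conditions: i-Bu2AlH (1.2 equiv), CH2Cl2, −78 °C; aq. potassium sodium tartrate
Reagents that add atoms: none
Why: partial reduction of a lactone to the lactol, in which the tetrahedral aluminate persists at −78 °C and the non-basic hydride leaves C3 and C4 unchanged.

Step 11
Reactants: 17 lactol; 18 4-bromo-1,2-bis(benzyloxy)benzene
Product: 20 (1S,2S,3R)-2-benzyloxy-1-[3,4-bis(benzyloxy)phenyl]-3-(4-benzyloxy-2-hydroxyphenyl)-3-(catechin-6-yl residue)propan-1-ol, via arylmagnesium bromide 19 (not isolated)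
Conditions: 18, Mg, THF, rt (3.5 equiv of 19); then 17, MgBr2·OEt2, CH2Cl2/THF, −40 → 0 °C; aq. NH4Cl
Reagents that add atoms: none
Why: Grignard addition to a lactol through its open hydroxy aldehyde under chelation control (Cram chelate model), in which magnesium bridges the aldehyde oxygen and the C2 benzyloxy oxygen and the aryl group enters anti to the bulky diarylmethyl group, which should set the carbinol centre as S.

Step 12
Reactants: 20 phenol carbinol
Product: 21 (2R,3S,4R)-3,7-bis(benzyloxy)-2-[3,4-bis(benzyloxy)phenyl]-4-(catechin-6-yl residue)chromane, the benzylated fisetinidol-(4β→6)-8-bromocatechin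
Conditions: PPh3, i-PrO2CN=NCO2i-Pr, THF, 0 °C → rt
Reagents that add atoms: none
Why: intramolecular Mitsunobu etherification (6-exo-tet), in which the ring A phenol displaces the activated benzylic alcohol with inversion, turning the 1S carbinol into the 2R centre trans to the 3-benzyloxy group.

Step 13
Reactants: 22 7-hydroxy-4H-chromen-4-one
Product: 23 7-(benzyloxy)-4H-chromen-4-one
Conditions: BnBr, K2CO3, DMF, rt
Reagents that add atoms: benzyl bromide BrCc1ccccc1
Why: Williamson etherification of the only acidic hydroxyl group.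

Step 14
Reactants: 23 7-(benzyloxy)chromone; 24 3,4-bis(benzyloxy)phenylboronic acid
Product: 25 (2S)-7-benzyloxy-2-[3,4-bis(benzyloxy)phenyl]chroman-4-one
Conditions: Pd(OCOCF3)2 (5 mol%), (R)-4-tert-butyl-2-(pyridin-2-yl)-4,5-dihydrooxazole (6 mol%), NH4PF6 (30 mol%), H2O (5 equiv), ClCH2CH2Cl, 60 °C
Reagents that add atoms: none
Why: palladium-catalysed asymmetric conjugate addition of an arylboronic acid to a chromone, in which the chiral pyridine-oxazoline ligand selects the face of C2 for aryl–palladium insertion and protonation of the palladium enolate releases the flavanone.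

Step 15
Reactants: 25 (2S)-flavanone
Product: 26 N-tosylhydrazone of 25
Conditions: TsNHNH2, MeOH, 50 °C
Reagents that add atoms: p-toluenesulfonyl hydrazide Cc1ccc(cc1)S(=O)(=O)NN
Why: condensation of a ketone with a sulfonyl hydrazide under neutral conditions, which avoids the base-induced ring opening that would racemise C2.

Step 16
Reactants: 21 dimeric C8 bromide; 26 flavanone tosylhydrazone
Product: 28 benzylated dimer carrying a (2S)-7-benzyloxy-2-[3,4-bis(benzyloxy)phenyl]-2H-chromen-4-yl group on catechin C8, via 4-diazoflavan 27 (not isolated)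
Conditions: Pd2(dba)3 (2.5 mol%), 2-dicyclohexylphosphino-2',4',6'-triisopropylbiphenyl (10 mol%), LiOt-Bu (2.5 equiv), 1,4-dioxane, 90 °C
Reagents that add atoms: none
Why: Barluenga coupling, in which base converts the hydrazone into the diazo compound (Bamford–Stevens), the arylpalladium bromide from oxidative addition forms a palladium carbene, aryl migration and β-hydride elimination from C3 give the C3=C4 alkene, and C2 is not involved.

Step 17
Reactants: 28 4-aryl-flav-3-ene
Product: 30 benzylated trimer with a free 3-OH in the (2R,3S,4S) unit on C8, via C3 alkylborane 29 (not isolated)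
Conditions: BH3·THF, THF, 0 °C → rt; then NaOH, H2O2, H2O, 0 °C → rt
Reagents that add atoms: hydrogen peroxide OO
Why: hydroboration–oxidation, in which boron and hydrogen add syn from the face anti to the C2 aryl group with boron at the non-benzylic C3, so that after oxidation with retention the 3-OH is trans to both the C2 and the C4 aryl groups.

Step 18
Reactants: 30 dodeca-O-benzyl trimer
Product: 31 fisetinidol-(4α→8)-[fisetinidol-(4β→6)]-catechin
Conditions: H2 (1 atm), Pd(OH)2/C, THF/MeOH/H2O, rt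
Reagents that add atoms: none
Why: catalytic hydrogenolysis of the twelve benzyl ethers under neutral conditions, which should leave the acid-sensitive interflavan bonds and all eight stereocentres unchanged.

**Compound list**

1 | (+)-catechin | O[C@H]1Cc2c(O)cc(O)cc2O[C@@H]1c1ccc(O)c(O)c1 | starting material
2 | 5,7,3',4'-tetra-O-benzylcatechin | c1c(OCc9ccccc9)c2c(cc1OCc9ccccc9)O[C@H](c8ccc(OCc9ccccc9)c(OCc9ccccc9)c8)[C@@H](O)C2 | intermediate
3 | 3,5,7,3',4'-penta-O-benzylcatechin | c1c(OCc9ccccc9)c2c(cc1OCc9ccccc9)O[C@H](c8ccc(OCc9ccccc9)c(OCc9ccccc9)c8)[C@@H](OCc9ccccc9)C2 | intermediate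
4 | 8-bromo-penta-O-benzylcatechin | c1c(OCc9ccccc9)c2c(c(Br)c1OCc9ccccc9)O[C@H](c8ccc(OCc9ccccc9)c(OCc9ccccc9)c8)[C@@H](OCc9ccccc9)C2 | intermediate
5 | 8-bromo-6-iodo-penta-O-benzylcatechin | Ic1c(OCc9ccccc9)c2c(c(Br)c1OCc9ccccc9)O[C@H](c8ccc(OCc9ccccc9)c(OCc9ccccc9)c8)[C@@H](OCc9ccccc9)C2 | intermediate
6 | 4-(benzyloxy)-2-hydroxybenzaldehyde | O=Cc1ccc(OCc2ccccc2)cc1O | starting material
7 | 4-(benzyloxy)-2-(tert-butyldimethylsilyloxy)benzaldehyde | O=Cc1ccc(OCc2ccccc2)cc1O[Si](C)(C)C(C)(C)C | intermediate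
8 | (8-bromo-penta-O-benzylcatechin-6-yl)magnesium chloride | Cl[Mg]c1c(OCc9ccccc9)c2c(c(Br)c1OCc9ccccc9)O[C@H](c8ccc(OCc9ccccc9)c(OCc9ccccc9)c8)[C@@H](OCc9ccccc9)C2 | intermediate
9 | [4-benzyloxy-2-(tert-butyldimethylsilyloxy)phenyl](catechin-6-yl residue)methanol, both carbinol epimers, formed as its magnesium alkoxide | O(Cc9ccccc9)c1ccc(c(O[Si](C)(C)C(C)(C)C)c1)C(O)c1c(OCc9ccccc9)c2c(c(Br)c1OCc9ccccc9)O[C@H](c8ccc(OCc9ccccc9)c(OCc9ccccc9)c8)[C@@H](OCc9ccccc9)C2 | intermediate
10 | (4-benzyloxy-2-hydroxyphenyl)(catechin-6-yl residue)methanol, both carbinol epimers | O(Cc9ccccc9)c1ccc(c(O)c1)C(O)c1c(OCc9ccccc9)c2c(c(Br)c1OCc9ccccc9)O[C@H](c8ccc(OCc9ccccc9)c(OCc9ccccc9)c8)[C@@H](OCc9ccccc9)C2 | intermediate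
11 | 5-benzyloxy-2-[(catechin-6-yl residue)(p-tolylsulfonyl)methyl]phenol, both epimers at the sulfonyl carbon | O(Cc9ccccc9)c1ccc(c(O)c1)C(S(=O)(=O)c5ccc(C)cc5)c1c(OCc9ccccc9)c2c(c(Br)c1OCc9ccccc9)O[C@H](c8ccc(OCc9ccccc9)c(OCc9ccccc9)c8)[C@@H](OCc9ccccc9)C2 | intermediate
12 | benzyloxyacetyl chloride | O=C(Cl)COCc1ccccc1 | starting material
13 | 4-nitrophenyl benzyloxyacetate | O=C(COCc1ccccc1)Oc1ccc(cc1)[N+](=O)[O-] | intermediate
14 | 3-benzyloxy-6-[(catechin-6-yl residue)methylidene]cyclohexa-2,4-dien-1-one (ring A o-quinone methide, E expected) | O=C1C=C(OCc9ccccc9)C=CC1=Cc1c(OCc9ccccc9)c2c(c(Br)c1OCc9ccccc9)O[C@H](c8ccc(OCc9ccccc9)c(OCc9ccccc9)c8)[C@@H](OCc9ccccc9)C2 | intermediate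
15 | (Z)-2-benzyloxy-1-oxidoethenyl derivative of the (5aR,10bS)-N-mesityl indeno-triazolo-oxazinium (azolium enolate, zwitterion) | Cc1cc(C)c(c(C)c1)-[n+]1c(/C([O-])=C/OCc9ccccc9)n2[C@H]3c4ccccc4C[C@H]3OCc2n1 | intermediate
16 | (3S,4R)-3,7-bis(benzyloxy)-4-(catechin-6-yl residue)chroman-2-one, 3,4-cis | O(Cc9ccccc9)c1ccc2c(c1)OC(=O)[C@@H](OCc9ccccc9)[C@H]2c1c(OCc9ccccc9)c2c(c(Br)c1OCc9ccccc9)O[C@H](c8ccc(OCc9ccccc9)c(OCc9ccccc9)c8)[C@@H](OCc9ccccc9)C2 | intermediate
17 | (3S,4R)-3,7-bis(benzyloxy)-4-(catechin-6-yl residue)chroman-2-ol, both anomers | O(Cc9ccccc9)c1ccc2c(c1)OC(O)[C@@H](OCc9ccccc9)[C@H]2c1c(OCc9ccccc9)c2c(c(Br)c1OCc9ccccc9)O[C@H](c8ccc(OCc9ccccc9)c(OCc9ccccc9)c8)[C@@H](OCc9ccccc9)C2 | intermediate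
18 | 4-bromo-1,2-bis(benzyloxy)benzene | Brc1ccc(OCc2ccccc2)c(OCc2ccccc2)c1 | starting material
19 | [3,4-bis(benzyloxy)phenyl]magnesium bromide | Br[Mg]c1ccc(OCc2ccccc2)c(OCc2ccccc2)c1 | intermediate
20 | (1S,2S,3R)-2-benzyloxy-1-[3,4-bis(benzyloxy)phenyl]-3-(4-benzyloxy-2-hydroxyphenyl)-3-(catechin-6-yl residue)propan-1-ol | O(Cc9ccccc9)c1ccc(c(O)c1)[C@@H]([C@H](OCc9ccccc9)[C@@H](O)c8ccc(OCc9ccccc9)c(OCc9ccccc9)c8)c1c(OCc9ccccc9)c2c(c(Br)c1OCc9ccccc9)O[C@H](c8ccc(OCc9ccccc9)c(OCc9ccccc9)c8)[C@@H](OCc9ccccc9)C2 | intermediate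
21 | benzylated fisetinidol-(4β→6)-8-bromocatechin, upper unit (2R,3S,4R) | O(Cc9ccccc9)c1ccc2c(c1)O[C@H](c8ccc(OCc9ccccc9)c(OCc9ccccc9)c8)[C@@H](OCc9ccccc9)[C@H]2c1c(OCc9ccccc9)c2c(c(Br)c1OCc9ccccc9)O[C@H](c8ccc(OCc9ccccc9)c(OCc9ccccc9)c8)[C@@H](OCc9ccccc9)C2 | intermediate
22 | 7-hydroxy-4H-chromen-4-one | O=c1ccoc2cc(O)ccc12 | starting material
23 | 7-(benzyloxy)-4H-chromen-4-one | O=c1ccoc2cc(OCc3ccccc3)ccc12 | intermediate
24 | 3,4-bis(benzyloxy)phenylboronic acid | OB(O)c1ccc(OCc2ccccc2)c(OCc2ccccc2)c1 | starting material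
25 | (2S)-7-benzyloxy-2-[3,4-bis(benzyloxy)phenyl]chroman-4-one | O=C1C[C@@H](c2ccc(OCc3ccccc3)c(OCc3ccccc3)c2)Oc2cc(OCc3ccccc3)ccc12 | intermediate
26 | N-tosylhydrazone of 25 | Cc1ccc(cc1)S(=O)(=O)NN=C1C[C@@H](c2ccc(OCc3ccccc3)c(OCc3ccccc3)c2)Oc2cc(OCc3ccccc3)ccc12 | intermediate
27 | (2S)-7-benzyloxy-2-[3,4-bis(benzyloxy)phenyl]-4-diazochromane | [N-]=[N+]=C1C[C@@H](c2ccc(OCc3ccccc3)c(OCc3ccccc3)c2)Oc2cc(OCc3ccccc3)ccc12 | intermediate
28 | compound 21 with bromine replaced by (2S)-7-benzyloxy-2-[3,4-bis(benzyloxy)phenyl]-2H-chromen-4-yl | O(Cc9ccccc9)c1ccc2c(c1)O[C@H](c8ccc(OCc9ccccc9)c(OCc9ccccc9)c8)[C@@H](OCc9ccccc9)[C@H]2c1c(OCc9ccccc9)c2c(c(C3=C[C@@H](c8ccc(OCc9ccccc9)c(OCc9ccccc9)c8)Oc4cc(OCc9ccccc9)ccc34)c1OCc9ccccc9)O[C@H](c8ccc(OCc9ccccc9)c(OCc9ccccc9)c8)[C@@H](OCc9ccccc9)C2 | intermediate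
29 | C3 borane of the unit on C8 (boron trans to the C2 and C4 aryl groups) | O(Cc9ccccc9)c1ccc2c(c1)O[C@H](c8ccc(OCc9ccccc9)c(OCc9ccccc9)c8)[C@@H](OCc9ccccc9)[C@H]2c1c(OCc9ccccc9)c2c(c([C@@H]3c4ccc(OCc9ccccc9)cc4O[C@H](c8ccc(OCc9ccccc9)c(OCc9ccccc9)c8)[C@H]3B)c1OCc9ccccc9)O[C@H](c8ccc(OCc9ccccc9)c(OCc9ccccc9)c8)[C@@H](OCc9ccccc9)C2 | intermediate
30 | dodeca-O-benzyl trimer, free 3-OH in the (2R,3S,4S) unit on C8 | O(Cc9ccccc9)c1ccc2c(c1)O[C@H](c8ccc(OCc9ccccc9)c(OCc9ccccc9)c8)[C@@H](OCc9ccccc9)[C@H]2c1c(OCc9ccccc9)c2c(c([C@@H]3c4ccc(OCc9ccccc9)cc4O[C@H](c8ccc(OCc9ccccc9)c(OCc9ccccc9)c8)[C@H]3O)c1OCc9ccccc9)O[C@H](c8ccc(OCc9ccccc9)c(OCc9ccccc9)c8)[C@@H](OCc9ccccc9)C2 | intermediate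
31 | fisetinidol-(4α→8)-[fisetinidol-(4β→6)]-catechin | Oc1ccc2c(c1)O[C@H](c1ccc(O)c(O)c1)[C@@H](O)[C@H]2c1c(O)c2c(c([C@@H]3c4ccc(O)cc4O[C@H](c4ccc(O)c(O)c4)[C@H]3O)c1O)O[C@H](c1ccc(O)c(O)c1)[C@@H](O)C2 | target

**Count and risks**

Total: 18 steps. Longest linear sequence: 13 steps (1–4, 6, 7, 9–12, 16–18) from (+)-catechin.

Steps most likely to fail:

Step 9. The azolium enolate may add too slowly to the crowded, donor-stabilised quinone methide, so that ester consumption without annulation and base-induced epimerisation at C3 take over. The fallback replaces the catalytic enolate by a stoichiometric auxiliary-bound one. Acid chloride 12 acylates lithiated (R)-4-benzyloxazolidin-2-one to give (R)-4-benzyl-3-(benzyloxyacetyl)oxazolidin-2-one F1. NaN(SiMe3)2 in THF at −78 °C converts it into its sodium (Z)-enolate F2. Two equivalents of this enolate are added to sulfone 11: the first releases quinone methide 14, the second adds to it in an auxiliary-controlled Michael addition to give the phenol imide F3. On warming, the phenoxide displaces the auxiliary from the exocyclic carbonyl, which returns the route to lactone 16.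

Step 16. Oxidative addition and carbene insertion at the di-ortho-substituted, electron-rich bromide may be slow, so that thermal decomposition of the diazo compound to the simple flavene and protodebromination prevail. The fallback uses polar organometallic addition in place of the palladium carbene. Bromide 21 is converted with t-BuLi (THF, −78 °C) into the C8 aryllithium F4 and transmetalated with anhydrous CeCl3 to the dichlorocerium reagent F5. This adds to the carbonyl group of flavanone 25 to give the tertiary 4-arylflavan-4-ol F6. Dehydration with methyl N-(triethylammoniosulfonyl)carbamate in toluene returns the route to flavene 28.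

Step 12. The oxyphosphonium of the dialkoxybenzylic alcohol may ionise, so that inversion is no longer clean and elimination competes. The fallback forms the C2–aryl bond on the intact ring and bypasses steps 11 and 12. Lactol 17 is treated with PhSO2H and CaCl2 in CH2Cl2 to give the 2-(phenylsulfonyl)chroman F7. The diarylzinc bis[3,4-bis(benzyloxy)phenyl]zinc F8, prepared from Grignard reagent 19 and ZnBr2, displaces the sulfonyl group through the cyclic oxocarbenium ion. The aryl group should enter on the face opposite to the cis 3-benzyloxy/4-aryl pair, which returns the route to 21.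

**Further compounds**

F1 | step 9 | (R)-4-benzyl-3-(benzyloxyacetyl)oxazolidin-2-one | O=C(COCc1ccccc1)N1[C@H](Cc2ccccc2)COC1=O
F2 | step 9 | sodium (Z)-enolate of F1 | [Na+].[O-]/C(=C\OCc1ccccc1)N1[C@H](Cc2ccccc2)COC1=O
F3 | step 9 | (2S,3R)-2-benzyloxy-3-(4-benzyloxy-2-hydroxyphenyl)-3-(catechin-6-yl residue)propanoyl imide of (R)-4-benzyloxazolidin-2-one | O(Cc9ccccc9)c1ccc(c(O)c1)[C@@H]([C@H](OCc9ccccc9)C(=O)N3[C@H](Cc9ccccc9)COC3=O)c1c(OCc9ccccc9)c2c(c(Br)c1OCc9ccccc9)O[C@H](c8ccc(OCc9ccccc9)c(OCc9ccccc9)c8)[C@@H](OCc9ccccc9)C2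
F4 | step 16 | C8 aryllithium from 21 | O(Cc9ccccc9)c1ccc2c(c1)O[C@H](c8ccc(OCc9ccccc9)c(OCc9ccccc9)c8)[C@@H](OCc9ccccc9)[C@H]2c1c(OCc9ccccc9)c2c(c([Li])c1OCc9ccccc9)O[C@H](c8ccc(OCc9ccccc9)c(OCc9ccccc9)c8)[C@@H](OCc9ccccc9)C2
F5 | step 16 | C8 aryl dichlorocerium reagent from F4 | O(Cc9ccccc9)c1ccc2c(c1)O[C@H](c8ccc(OCc9ccccc9)c(OCc9ccccc9)c8)[C@@H](OCc9ccccc9)[C@H]2c1c(OCc9ccccc9)c2c(c([Ce](Cl)Cl)c1OCc9ccccc9)O[C@H](c8ccc(OCc9ccccc9)c(OCc9ccccc9)c8)[C@@H](OCc9ccccc9)C2
F6 | step 16 | tertiary (2S)-4-arylflavan-4-ol on catechin C8, both C4 epimers | O(Cc9ccccc9)c1ccc2c(c1)O[C@H](c8ccc(OCc9ccccc9)c(OCc9ccccc9)c8)[C@@H](OCc9ccccc9)[C@H]2c1c(OCc9ccccc9)c2c(c(C3(O)C[C@@H](c8ccc(OCc9ccccc9)c(OCc9ccccc9)c8)Oc4cc(OCc9ccccc9)ccc34)c1OCc9ccccc9)O[C@H](c8ccc(OCc9ccccc9)c(OCc9ccccc9)c8)[C@@H](OCc9ccccc9)C2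
F7 | step 12 | (3S,4R)-3,7-bis(benzyloxy)-4-(catechin-6-yl residue)-2-(phenylsulfonyl)chromane, both anomers | O(Cc9ccccc9)c1ccc2c(c1)OC(S(=O)(=O)c5ccccc5)[C@@H](OCc9ccccc9)[C@H]2c1c(OCc9ccccc9)c2c(c(Br)c1OCc9ccccc9)O[C@H](c8ccc(OCc9ccccc9)c(OCc9ccccc9)c8)[C@@H](OCc9ccccc9)C2
F8 | step 12 | bis[3,4-bis(benzyloxy)phenyl]zinc | [Zn](c1ccc(OCc2ccccc2)c(OCc2ccccc2)c1)c1ccc(OCc2ccccc2)c(OCc2ccccc2)c1
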